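**Compound numbers.** 1 propargyl alcohol; 2 its TBDPS ether; 3 lithium acetylide; 4 silyloxy ynoate; 5 iodomethyl pinacol boronate; 6 alkenylalane; 7 (Z)-allylboronate; 8 O-benzylvanillin; 9 borate adduct; 10 α-methylene lactone; 11 3,4-bis(benzyloxy)aniline; 12 diazonium salt; 13 (E)-arylidene lactone; 14 arylidene lactone alcohol; 15 tri-O-benzyl furofuranone; 16 target.

## The problem

The target is a furo[3,4-c]furan-1-one lignan. A γ-butyrolactone (ring A: C1, O2, C3, C3a, C6a) is fused through the C3a–C6a bond to a tetrahydrofuran (ring B: C3a, C4, O5, C6, C6a). C3 carries a 4-hydroxy-3-methoxyphenyl group and C6 a 3,4-dihydroxyphenyl group. There are four contiguous stereocentres (3S, 3aR, 6S, 6aS), but they are not independent. A five–five fusion can only be cis, so C6a follows C3a. C6 is a benzylic ether carbon next to an electron-rich ring, so it can equilibrate under acid to the convex-face (exo) aryl arrangement that the target has. Only the trans pair C3/C3a therefore needs absolute control, which means one enantio-determining event. The two aryl groups differ and must arrive in separate, regiodefined operations. The catechol and the phenol are oxidation-prone and stay masked to the end. Both aryl-bearing carbons have benzylic C–O bonds that ionise in acid and can be hydrogenolysed, and the lactone with an oxygen on its β-branch is open to base-induced acyl migration. The enabling feature is ring A itself: a γ-aryl-γ-butyrolactone whose O2–C3 carbon and C3a are adjacent anti-configured centres is the retron of an aldehyde allylboration with an ester-bearing allylboronate. C6, the only carbon attached to C6a outside ring A, maps onto the α-methylene group that such a reaction leaves behind.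

## Retrosynthesis

Target 16 is traced to its tri-O-benzyl ether 15 by cutting the three phenolic O–benzyl bonds. No skeletal bond changes. Benzyl is preferred to silyl or acyl protection because it survives every acidic and organometallic step planned. The forward step must remove three aryl benzyl ethers without cleaving the two ring benzylic C–O bonds.

In 15 the O5–C6 bond of ring B is cut, which gives the (E)-arylidene lactone alcohol 14 (and its silyl ether 13). The neighbouring cut C6–C6a would be an aldol disconnection; it needs a lactone without an α-carbon branch and an aldol whose C6a outcome would have to be corrected. The cut C4–O5 would need a separately made C6 carbinol stereocentre and a leaving group on C4. Cutting O5–C6 places bond formation at the carbon best able to carry positive charge, needs no leaving group, and leaves C6 to settle thermodynamically. The forward reaction is an acid-triggered addition of the primary hydroxyl to the benzylic alkene carbon, with protonation at C6a in the only sense a cis-fused bicycle allows.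

In 13 the bond between the exocyclic alkene carbon and the catechol ring is cut. This gives the α-methylene lactone 10 and the arenediazonium salt 12, made in one step from aniline 11. A condensation route to the arylidene would again need an α-unbranched lactone; the arylation uses the alkene already present. Precursor 10 has one aryl ring fewer and only two stereocentres. The forward Heck–Matsuda reaction must arylate the methylene terminus and eliminate toward the benzylic hydrogens, not into the ring.

In 10 two bonds of ring A are cut together: the C4–C5 bond (C3a–C3 of the target) and the acyl C2–O1 bond. This leads through borate 9 to O-benzylvanillin 8 and the (Z)-allylboronate 7. The alternative of closing the lactone from a preformed hydroxy acid would need a separate anti-selective aldol-type construction and a later methylenation. The allylboration makes the C–C bond, both stereocentres, the ring and the methylene handle at once. The forward reaction must choose one aldehyde face, give the anti adduct, and lactonise only through the benzylic oxygen.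

Boronate 7 is cut at the bond between the alkene carbon and the CH2B group, which gives ynoate 4 and iodomethyl boronate 5 through alkenylalane 6. A syn hydroalumination fixes the alkene geometry that the key step converts into relative configuration. Ynoate 4 comes from silyl ether 2 by carboxylation of acetylide 3, and 2 from propargyl alcohol 1.

## Roads not taken

Alternative 1: Three bonds are cut at once (O5–C6, C3a–C6a and the acyl O2–C1 bond). The precursors are the cis-epoxy alcohol A1 and the arylidene malonate A2. In the forward cascade the alkoxide of A1 adds to A2, the malonate anion opens the epoxide at the non-benzylic carbon with inversion, and the released benzylic alkoxide lactonises onto the cis ester to give A3.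
- Merits: it is the most convergent option, builds both rings in one flask, and takes its absolute configuration from an asymmetric epoxidation, a proven source. On step count and on confidence in enantiocontrol it is at least equal to the chosen plan.
- Weak points: inversion at the future C3a means the trans C3/C3a relationship requires the cis epoxide. Cis epoxides come from Z-alkenes, the least satisfactory substrate class for titanium–tartrate epoxidation, and an oxirane on an electron-rich aryl ring ionises easily. The alkoxide addition to A2 is reversible, Payne rearrangement of A1 competes, and the malonate can also attack the activated benzylic epoxide carbon. A3 carries an extra ester that must be removed by decarboxylation.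
- Comparison: the chosen plan has stable intermediates and forms each bond in a separately controllable event. It pays with more steps and a catalytic step that is not yet demonstrated.

Alternative 2: The C4–C3a and O2–C3 bonds are cut, leading to the cis-dioxanone A4. Me3SiOTf would open the acyloxy acetal to a methylene oxocarbenium ion and a silyl carboxylate; the styrene closes ring B and the carboxylate captures the benzylic cation to close ring A.
- Merits: the product A5 is identical with 15, so this road reaches the penultimate compound in one step from an aldol-derived precursor with no surplus carbon. That is clearly shorter than steps 4 to 8 of the chosen plan.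
- Weak points: the oxocarbenium ion and the styrene are 1,5-related across the C6–C6a bond, and C6 bears an electron-rich aryl group, so 2-oxonia-Cope rearrangement and benzylic ionisation threaten the C6/C6a information. The five-membered Prins closure must beat these. C3a and C3 are both created under cationic conditions with no external control, and the β,γ-unsaturated aldol partner needed for A4 tends to move its double bond into conjugation.
- Comparison: the chosen plan never lets a cation choose among several electron-rich benzylic sites while stereocentres are being created; its only cationic step comes when the remaining centre is self-correcting.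

Alternative 3: The C3a–C6a and O2–C3 bonds are cut, leading to the cinnamyl ether malonate A6. Mn(OAc)3 generates the malonyl radical, which cyclises 5-exo onto the alkene; Cu(OAc)2 oxidises the benzylic radical, and the cis tert-butyl ester captures the cation with loss of isobutene to give A7.
- Merits: of the four options this key step is the closest to recognised routes to furofuranone lignans. It is short and forms both rings in one operation, so it is better than the chosen plan on precedent for ring construction and on step count.
- Weak points: the only stereocentre of A6 is a benzylic ether carbon made by conjugate addition of an alcohol, for which no dependable enantioselective version exists, so the road is in practice racemic or needs a resolution. Trivalent manganese in hot acetic acid meets three electron-rich aryl ethers. The C3 configuration is decided at cation capture. The tert-butyl ester costs an acidolysis and a decarboxylation.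
- Comparison: the chosen plan places the single enantio-determining event under catalyst control at the start; for a target required as one enantiomer this decides the matter.

Key step: step 4

Assumption: the (S)-configured phosphoric acid is taken to direct the allyl group to the Si face of aldehyde 8, by analogy with the Re-face preference of the (R)-acid with simple pinacol allyl- and crotylboronates; this sense has to be verified on the first run.

## Route

Step 1
Reactants: 1 prop-2-yn-1-ol
Product: 2 tert-butyl(diphenyl)(prop-2-yn-1-yloxy)silane
Conditions: TBDPSCl, imidazole, DMF, 0 °C → rt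
Reagents that add atoms: tert-butyl(chloro)diphenylsilane, CC(C)(C)[Si](Cl)(c1ccccc1)c1ccccc1
Why: Imidazole-promoted silylation of a primary alcohol; the acid-stable TBDPS group is chosen because it must outlast the acidic lactonisation of step 4 and the Heck–Matsuda medium of step 6.

Step 2
Reactants: 2 tert-butyl(diphenyl)(prop-2-yn-1-yloxy)silane
Product: 4 methyl 4-[(tert-butyldiphenylsilyl)oxy]but-2-ynoate, via lithium acetylide 3 (not isolated)
Conditions: n-BuLi, THF, −78 °C; then ClCO2Me, −78 → 0 °C
Reagents that add atoms: methyl chloroformate, COC(=O)Cl
Why: Deprotonation of the terminal alkyne and C-acylation of the acetylide with a chloroformate is the standard route to 2-ynoates; low temperature and inverse stoichiometry prevent a second addition.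

Step 3
Reactants: 4 methyl 4-[(tert-butyldiphenylsilyl)oxy]but-2-ynoate; 5 2-(iodomethyl)-4,4,5,5-tetramethyl-1,3,2-dioxaborolane
Product: 7 methyl (Z)-4-[(tert-butyldiphenylsilyl)oxy]-2-[(4,4,5,5-tetramethyl-1,3,2-dioxaborolan-2-yl)methyl]but-2-enoate, via alkenylalane 6 (not isolated)
Conditions: i-Bu2AlH, HMPA, THF, 0 °C; then 5, 0 °C → rt
Reagents that add atoms: none
Why: Conjugate hydroalumination of a 2-ynoate by the i-Bu2AlH–HMPA complex adds H and Al syn with aluminium α to the ester; the alkenylalane then attacks boron of 5 and migrates to carbon with loss of iodide (Matteson-type homologation) with retention, so the silyloxymethyl group ends trans to CH2B. Holding the alane at 0 °C keeps it from isomerising through its allenoate form.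

Step 4
Reactants: 7 methyl (Z)-4-[(tert-butyldiphenylsilyl)oxy]-2-[(4,4,5,5-tetramethyl-1,3,2-dioxaborolan-2-yl)methyl]but-2-enoate; 8 4-(benzyloxy)-3-methoxybenzaldehyde
Product: 10 (4R,5S)-5-[4-(benzyloxy)-3-methoxyphenyl]-4-{[(tert-butyldiphenylsilyl)oxy]methyl}-3-methylideneoxolan-2-one, via borate ester 9 (not isolated)
Conditions: (S)-TRIP [(S)-3,3′-bis(2,4,6-triisopropylphenyl)-1,1′-binaphthyl-2,2′-diyl hydrogen phosphate] (10 mol%), 4 Å MS, toluene, rt; then p-TsOH·H2O (10 mol%), CH2Cl2, rt
Reagents that add atoms: none
Why: Proposed new method: the phosphoric acid should hydrogen-bond through P–OH to the pseudo-axial ring oxygen of boronate 7 and through P=O to the formyl hydrogen of 8, so that the aldehyde adds through a closed six-membered chair in which the alkene carbon bearing CH2OSi bonds to the carbonyl carbon and boron passes to oxygen, giving borate 9. The closest known reaction types are the chiral phosphoric acid-catalysed allyl- and (E)-crotylboration of aryl aldehydes with pinacol boronates and the TfOH- or Sc(OTf)3-catalysed additions of 2-alkoxycarbonyl allylboronates that end in α-methylene-γ-butyrolactones; what is untested is the pairing of the weak chiral acid with the ester-deactivated boronate. Ring A then closes by a 5-exo-trig acyl substitution in which the boron-bound benzylic oxygen of 9 attacks the ester carbonyl and methoxide leaves on boron, catalytic TsOH completing it. C5 of 10 is set by the catalyst, the (S)-acid being expected to expose the Si face of 8. C4 is set relative to C5 by the alkene geometry, because the silyloxymethyl group trans to CH2B lies equatorial in the chair beside the equatorial aryl group, which gives the anti adduct and hence the trans lactone. The step needs enantioface selectivity, which rests on the catalyst and is helped by the very slow uncatalysed addition of ester-bearing boronates at room temperature. It also needs anti selectivity and lactonisation through the benzylic oxygen only: the (Z)-alkene secures the first, the trans lactone is also the thermodynamic isomer so that any acid-induced ionisation at the electron-rich benzylic carbon recloses to the same product without touching C4, and the acid-stable silyl ether on the primary oxygen secures the second.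

Step 5
Reactants: 11 3,4-bis(benzyloxy)aniline
Product: 12 3,4-bis(benzyloxy)benzenediazonium tetrafluoroborate
Conditions: t-BuONO, 48% aq. HBF4, EtOH, 0 °C; precipitation with Et2O
Reagents that add atoms: tert-butyl nitrite, CC(C)(C)ON=O; tetrafluoroboric acid, [H+].F[B-](F)(F)F
Why: Diazotisation of an aniline with an alkyl nitrite in the presence of HBF4; electron-rich arenediazonium tetrafluoroborates precipitate as storable solids.

Step 6
Reactants: 10 (4R,5S)-5-[4-(benzyloxy)-3-methoxyphenyl]-4-{[(tert-butyldiphenylsilyl)oxy]methyl}-3-methylideneoxolan-2-one; 12 3,4-bis(benzyloxy)benzenediazonium tetrafluoroborate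
Product: 13 (3E,4R,5S)-5-[4-(benzyloxy)-3-methoxyphenyl]-3-{[3,4-bis(benzyloxy)phenyl]methylidene}-4-{[(tert-butyldiphenylsilyl)oxy]methyl}oxolan-2-one
Conditions: Pd(OAc)2 (5 mol%), NaOAc, MeCN, rt
Reagents that add atoms: none
Why: Heck–Matsuda arylation: the diazonium salt adds oxidatively to zerovalent palladium formed in situ, syn carbopalladation places the aryl group on the unsubstituted methylene terminus, and syn β-hydride elimination toward the benzylic hydrogens gives the conjugated (E)-arylidene lactone. Room temperature and acetate buffering limit re-addition of the palladium hydride, so C4 is untouched; the alkene geometry is of no consequence for step 8.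

Step 7
Reactants: 13 (3E,4R,5S)-5-[4-(benzyloxy)-3-methoxyphenyl]-3-{[3,4-bis(benzyloxy)phenyl]methylidene}-4-{[(tert-butyldiphenylsilyl)oxy]methyl}oxolan-2-one
Product: 14 (3E,4R,5S)-5-[4-(benzyloxy)-3-methoxyphenyl]-3-{[3,4-bis(benzyloxy)phenyl]methylidene}-4-(hydroxymethyl)oxolan-2-one
Conditions: HF·pyridine, pyridine, THF, 0 °C → rt
Reagents that add atoms: none
Why: Fluoride-mediated cleavage of a primary silyl ether; the buffered, non-basic medium avoids a free alkoxide, which would attack the lactone carbonyl in a 5-exo-trig acyl transfer.

Step 8
Reactants: 14 (3E,4R,5S)-5-[4-(benzyloxy)-3-methoxyphenyl]-3-{[3,4-bis(benzyloxy)phenyl]methylidene}-4-(hydroxymethyl)oxolan-2-one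
Product: 15 (3S,3aR,6S,6aS)-3-[4-(benzyloxy)-3-methoxyphenyl]-6-[3,4-bis(benzyloxy)phenyl]tetrahydro-1H,3H-furo[3,4-c]furan-1-one
Conditions: TfOH (10 mol%), CH2Cl2, −20 → 0 °C
Reagents that add atoms: none
Why: Acid-catalysed intramolecular oxa-Michael addition (hydroalkoxylation): protonation of the lactone carbonyl gives a hydroxyallyl cation whose charge sits on the benzylic carbon and in the 3,4-bis(benzyloxy)phenyl ring, and the primary hydroxyl captures it; the formally 5-endo-trig closure is open because the reacting carbon is cationic and the former double bond can rotate. Tautomerisation of the ketene hemiacetal protonates C6a in the only sense compatible with a cis-fused bicycle, and C6, formed reversibly, should settle in the exo-aryl (6S) configuration under thermodynamic control.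

Step 9
Reactants: 15 (3S,3aR,6S,6aS)-3-[4-(benzyloxy)-3-methoxyphenyl]-6-[3,4-bis(benzyloxy)phenyl]tetrahydro-1H,3H-furo[3,4-c]furan-1-one
Product: 16 (3S,3aR,6S,6aS)-6-(3,4-dihydroxyphenyl)-3-(4-hydroxy-3-methoxyphenyl)tetrahydro-1H,3H-furo[3,4-c]furan-1-one
Conditions: H2 (1 atm), 10% Pd/C, EtOAc–MeOH, rt, stopped at complete debenzylation
Reagents that add atoms: none
Why: Catalytic hydrogenolysis of aryl benzyl ethers, which at atmospheric pressure in a weakly polar solvent is faster than cleavage of the ring benzylic C–O bonds; no stereocentre is involved.

## Compound list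

1 | prop-2-yn-1-ol (propargyl alcohol) | C#CCO | starting material
2 | tert-butyl(diphenyl)(prop-2-yn-1-yloxy)silane | C#CCO[Si](c1ccccc1)(c1ccccc1)C(C)(C)C | intermediate
3 | lithium 3-[(tert-butyldiphenylsilyl)oxy]prop-1-yn-1-ide | [Li]C#CCO[Si](c1ccccc1)(c1ccccc1)C(C)(C)C | intermediate
4 | methyl 4-[(tert-butyldiphenylsilyl)oxy]but-2-ynoate | COC(=O)C#CCO[Si](c1ccccc1)(c1ccccc1)C(C)(C)C | intermediate
5 | 2-(iodomethyl)-4,4,5,5-tetramethyl-1,3,2-dioxaborolane | ICB1OC(C)(C)C(C)(C)O1 | starting material
6 | methyl (E)-4-[(tert-butyldiphenylsilyl)oxy]-2-(diisobutylalumanyl)but-2-enoate (H and Al cis) | COC(=O)/C([Al](CC(C)C)CC(C)C)=C\CO[Si](c1ccccc1)(c1ccccc1)C(C)(C)C | intermediate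
7 | methyl (Z)-4-[(tert-butyldiphenylsilyl)oxy]-2-[(4,4,5,5-tetramethyl-1,3,2-dioxaborolan-2-yl)methyl]but-2-enoate | COC(=O)/C(CB1OC(C)(C)C(C)(C)O1)=C\CO[Si](c1ccccc1)(c1ccccc1)C(C)(C)C | intermediate
8 | 4-(benzyloxy)-3-methoxybenzaldehyde (O-benzylvanillin) | COc1cc(C=O)ccc1OCc1ccccc1 | starting material
9 | methyl (3R,4S)-4-[4-(benzyloxy)-3-methoxyphenyl]-3-{[(tert-butyldiphenylsilyl)oxy]methyl}-2-methylidene-4-[(4,4,5,5-tetramethyl-1,3,2-dioxaborolan-2-yl)oxy]butanoate | COc1cc([C@@H](OB2OC(C)(C)C(C)(C)O2)[C@@H](CO[Si](c2ccccc2)(c2ccccc2)C(C)(C)C)C(=C)C(=O)OC)ccc1OCc1ccccc1 | intermediate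
10 | (4R,5S)-5-[4-(benzyloxy)-3-methoxyphenyl]-4-{[(tert-butyldiphenylsilyl)oxy]methyl}-3-methylideneoxolan-2-one | COc1cc([C@H]2OC(=O)C(=C)[C@@H]2CO[Si](c3ccccc3)(c3ccccc3)C(C)(C)C)ccc1OCc1ccccc1 | intermediate
11 | 3,4-bis(benzyloxy)aniline | Nc1ccc(OCc2ccccc2)c(OCc2ccccc2)c1 | starting material
12 | 3,4-bis(benzyloxy)benzenediazonium tetrafluoroborate | N#[N+]c1ccc(OCc2ccccc2)c(OCc2ccccc2)c1.F[B-](F)(F)F | intermediate
13 | (3E,4R,5S)-5-[4-(benzyloxy)-3-methoxyphenyl]-3-{[3,4-bis(benzyloxy)phenyl]methylidene}-4-{[(tert-butyldiphenylsilyl)oxy]methyl}oxolan-2-one | COc1cc([C@H]2OC(=O)/C(=C/c3ccc(OCc4ccccc4)c(OCc4ccccc4)c3)[C@@H]2CO[Si](c3ccccc3)(c3ccccc3)C(C)(C)C)ccc1OCc1ccccc1 | intermediate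
14 | (3E,4R,5S)-5-[4-(benzyloxy)-3-methoxyphenyl]-3-{[3,4-bis(benzyloxy)phenyl]methylidene}-4-(hydroxymethyl)oxolan-2-one | COc1cc([C@H]2OC(=O)/C(=C/c3ccc(OCc4ccccc4)c(OCc4ccccc4)c3)[C@@H]2CO)ccc1OCc1ccccc1 | intermediate
15 | (3S,3aR,6S,6aS)-3-[4-(benzyloxy)-3-methoxyphenyl]-6-[3,4-bis(benzyloxy)phenyl]tetrahydro-1H,3H-furo[3,4-c]furan-1-one | COc1cc([C@H]2OC(=O)[C@H]3[C@@H]2CO[C@@H]3c2ccc(OCc4ccccc4)c(OCc4ccccc4)c2)ccc1OCc1ccccc1 | intermediate
16 | (3S,3aR,6S,6aS)-6-(3,4-dihydroxyphenyl)-3-(4-hydroxy-3-methoxyphenyl)tetrahydro-1H,3H-furo[3,4-c]furan-1-one | COc1cc([C@H]2OC(=O)[C@H]3[C@@H]2CO[C@@H]3c2ccc(O)c(O)c2)ccc1O | target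

## Step count and least certain steps

Total: 9 steps. Longest linear sequence: 8 steps (steps 1, 2, 3, 4, 6, 7, 8, 9); step 5 is a one-step side branch.

Step 4 (key step, proposed new method). The weak chiral acid may not accelerate the ester-deactivated, γ-substituted boronate enough. Conversion would then stall, or on warming an uncatalysed pathway would take over and facial selectivity would erode. The fallback replaces catalyst control by a covalently bound auxiliary on the ester, a known mode of stereocontrol for 2-alkoxycarbonyl allylboronates. It sets out from 2: acetylide 3 is acylated with 8-phenylmenthyl chloroformate (the enantiomer that leads to the drawn configuration of 10) to give the 8-phenylmenthyl ynoate F1. Hydroalumination with i-Bu2AlH–HMPA gives the alkenylalane F2, which is trapped with 5 as in step 3 to give the 8-phenylmenthyl (Z)-allylboronate F3. Addition of F3 to 8 under Sc(OTf)3 catalysis in toluene at −78 °C, where the aryl-bearing auxiliary shields one face of the allyl unit, gives the borate adduct F4. Acid-induced lactonisation expels the auxiliary and returns to the route at 10. The facial preference of the auxiliary has to be established on the first run, which fixes the enantiomer to be used.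

Step 8. The most likely failure is acyl transfer: the primary hydroxyl attacks the activated lactone carbonyl instead of the benzylic carbon, which frees the guaiacyl carbinol and diverts material toward a regioisomeric bicycle. A second possibility is insufficient ionisation at an acidity the benzyl ethers tolerate. The fallback triggers the closure with an electrophile instead of a proton. It sets out from 14: NBS in CH2Cl2 at −20 °C forms the bromonium/benzylic cation at the electron-rich styrenic alkene, and anti capture by the hydroxyl, which from the (E)-alkene places the aryl group exo, gives the 6a-bromo furofuranone F5. Radical-chain debromination with Bu3SnH and AIBN in toluene at 80 °C delivers hydrogen to the ring-fusion radical in the only possible cis-fused sense and returns to the route at 15. A zinc reduction is avoided because its enolate would expel the β-alkoxy group.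

Step 6. The palladium hydride may re-add and move the double bond into the lactone ring, which would erase C4. The electron-rich diazonium salt may also decompose (reduction, azo coupling onto the alkoxyarenes) before it couples. The fallback changes the aryl donor and the catalytic manifold. It sets out from 10: Mizoroki–Heck arylation with purchased 1,2-bis(benzyloxy)-4-iodobenzene (Pd(OAc)2, KOAc, n-Bu4NBr, DMF, 80 °C) uses a stable aryl halide in the neutral palladium manifold with acetate-assisted removal of the hydride. Arylation of substituted α-methylene-γ-lactones to (E)-arylidene lactones is established under such conditions. It returns to the route at 13.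

Step 9. Over-reduction is the risk: hydrogenolysis of the benzylic C3–O2 or C6–O5 bond once the benzyl ethers have gone. The fallback is a non-reductive dealkylation. It sets out from 15: BCl3 with pentamethylbenzene as cation scavenger in CH2Cl2 at −78 °C cleaves the three aryl benzyl ethers and reaches 16 directly.

## Further compounds

F1 | step 4 | 8-phenylmenthyl 4-[(tert-butyldiphenylsilyl)oxy]but-2-ynoate (auxiliary drawn without its configuration in F1–F4) | CC1CCC(C(C1)OC(=O)C#CCO[Si](c1ccccc1)(c1ccccc1)C(C)(C)C)C(C)(C)c1ccccc1
F2 | step 4 | 8-phenylmenthyl (E)-4-[(tert-butyldiphenylsilyl)oxy]-2-(diisobutylalumanyl)but-2-enoate | CC1CCC(C(C1)OC(=O)/C([Al](CC(C)C)CC(C)C)=C\CO[Si](c1ccccc1)(c1ccccc1)C(C)(C)C)C(C)(C)c1ccccc1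
F3 | step 4 | 8-phenylmenthyl (Z)-4-[(tert-butyldiphenylsilyl)oxy]-2-[(4,4,5,5-tetramethyl-1,3,2-dioxaborolan-2-yl)methyl]but-2-enoate | CC1CCC(C(C1)OC(=O)/C(CB1OC(C)(C)C(C)(C)O1)=C\CO[Si](c1ccccc1)(c1ccccc1)C(C)(C)C)C(C)(C)c1ccccc1
F4 | step 4 | 8-phenylmenthyl (3R,4S)-4-[4-(benzyloxy)-3-methoxyphenyl]-3-{[(tert-butyldiphenylsilyl)oxy]methyl}-2-methylidene-4-[(4,4,5,5-tetramethyl-1,3,2-dioxaborolan-2-yl)oxy]butanoate | COc1cc([C@@H](OB2OC(C)(C)C(C)(C)O2)[C@@H](CO[Si](c2ccccc2)(c2ccccc2)C(C)(C)C)C(=C)C(=O)OC2CC(C)CCC2C(C)(C)c2ccccc2)ccc1OCc1ccccc1
F5 | step 8 | (3S,3aR,6R,6aR)-3-[4-(benzyloxy)-3-methoxyphenyl]-6-[3,4-bis(benzyloxy)phenyl]-6a-bromotetrahydro-1H,3H-furo[3,4-c]furan-1-one | COc1cc([C@H]2OC(=O)[C@@]3(Br)[C@@H]2CO[C@@H]3c2ccc(OCc4ccccc4)c(OCc4ccccc4)c2)ccc1OCc1ccccc1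
F0 | step 6 | none | none
F0 | step 9 | none | none
A1 | alternative 1 | [(2S,3R)-3-[4-(benzyloxy)-3-methoxyphenyl]oxiran-2-yl]methanol (cis epoxide) | OC[C@@H]1O[C@@H]1c1ccc(OCc2ccccc2)c(OC)c1
A2 | alternative 1 | dibenzyl 2-{[3,4-bis(benzyloxy)phenyl]methylidene}propanedioate | O=C(OCc1ccccc1)C(=Cc1ccc(OCc2ccccc2)c(OCc2ccccc2)c1)C(=O)OCc1ccccc1
A3 | alternative 1 | tri-O-benzyl target carrying a benzyl ester on C6a | COc1cc([C@H]2OC(=O)[C@@]3(C(=O)OCc4ccccc4)[C@@H]2CO[C@@H]3c2ccc(OCc4ccccc4)c(OCc4ccccc4)c2)ccc1OCc1ccccc1
A4 | alternative 2 | (5S,6S)-5-[(E)-2-[4-(benzyloxy)-3-methoxyphenyl]ethenyl]-6-[3,4-bis(benzyloxy)phenyl]-1,3-dioxan-4-one (cis) | O=C1OCO[C@H](c2ccc(OCc3ccccc3)c(OCc3ccccc3)c2)[C@@H]1/C=C/c1ccc(OCc2ccccc2)c(OC)c1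
A5 | alternative 2 | tri-O-benzyl target, identical with 15 | COc1cc([C@H]2OC(=O)[C@H]3[C@@H]2CO[C@@H]3c2ccc(OCc4ccccc4)c(OCc4ccccc4)c2)ccc1OCc1ccccc1
A6 | alternative 3 | di-tert-butyl 2-[(S)-[3,4-bis(benzyloxy)phenyl]{[(E)-3-[4-(benzyloxy)-3-methoxyphenyl]prop-2-en-1-yl]oxy}methyl]propanedioate | CC(C)(C)OC(=O)C(C(=O)OC(C)(C)C)[C@H](OC/C=C/c1ccc(OCc2ccccc2)c(OC)c1)c1ccc(OCc2ccccc2)c(OCc2ccccc2)c1
A7 | alternative 3 | tri-O-benzyl target carrying a tert-butyl ester on C6a | COc1cc([C@H]2OC(=O)[C@@]3(C(=O)OC(C)(C)C)[C@@H]2CO[C@@H]3c2ccc(OCc4ccccc4)c(OCc4ccccc4)c2)ccc1OCc1ccccc1
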